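| flask | starting material | second substrate | coupling partner | free catalyst | temperature | remark | time |
|---|---|---|---|---|---|---|---|
| autumn | 0.20 M | 1 equiv | 1.8 equiv | 0.1 mol% | 35 °C | run made earlier |  |
| south | 0.20 M | 1.00 equiv | 1.20 equiv | 0.2 mol% | 55 °C |  | 50 min |
| north-west | 0.20 M | 1.00 equiv | 1.20 equiv | 0.1 mol% | 35 °C |  | 50 min |

autumn run (percent of the starting material charged)

| time / min | target / % | starting material / % |
|---|---|---|
| 1.50 | 1.7 | 97.3 |
| 5.00 | 4.0 | 96.7 |
| 8.00 | 5.5 | 94.2 |
| 12.0 | 10.2 | 90.5 |
| 20.0 | 16.6 | 82.5 |
| 25.0 | 19.0 | 82.7 |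
| 30.0 | 23.0 | 78.8 |

(readings scatter by 1 percentage point)

1. which of the two ends with the higher amount of target, in percent of the starting material charged ("neither" if they lie within 2 percentage points) (south / north-west / neither)
2. target at the end, in percent of the starting material charged, south
3. target at the end, in percent of the starting material charged, north-west

Per minute was the unit I wanted: the fraction of the coupling partner that the catalyst turned into target. The autumn target climbed almost in a straight line to 23.0 % at 30.0 min, so I took its rate as independent of c(starting material). I guessed it proportional to c(coupling partner) and to the catalyst charge, a pseudo-first-order loss of partner. With one partner per target, the autumn charge of 1.8 equiv and that last scattered reading gave 0.004557 min⁻¹, my coupling constant, at that loading and temperature.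

North-west shares both, so I reckoned from its 1.20 equiv a target of 24.5 % at 50 min. For south I multiplied the constant by 2.00 for catalyst and got 43.9 % before any guessed gain from heat, so I expected south higher.

The forecast said south, with 75 % (range 48 % to 95 %) for south and 30 % for north-west, taking south as “about 8× faster”. The flasks gave 49.8 % in south and 27.7 % in north-west.

    starting material + free catalyst ⇌ catalyst intermediate A (K = 67.0 M⁻¹, k = 1.66 M⁻¹ s⁻¹, Ea = 58.0 kJ mol⁻¹, ΔH = −50.0 kJ mol⁻¹)
    coupling partner + catalyst intermediate A → free catalyst + target (k = 1.19 M⁻¹ s⁻¹, Ea = 49.0 kJ mol⁻¹)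
    second substrate + free catalyst ⇌ catalyst intermediate B (K = 3.00 M⁻¹, k = 1.47 M⁻¹ s⁻¹, Ea = 63.0 kJ mol⁻¹, ΔH = −59.0 kJ mol⁻¹)
    coupling partner + catalyst intermediate B → free catalyst + second product (k = 0.396 M⁻¹ s⁻¹, Ea = 57.0 kJ mol⁻¹)
    coupling partner → decomposed reagent (k = 1.01 × 10⁻⁴ s⁻¹, Ea = 101 kJ mol⁻¹)
    (constants at 35 °C)

North-west held 27.7 % against the 24.5 % that my coupling constant of 0.00456 min⁻¹ had given. South, with 0.205 % of its partner left at 50.0 min, the limiting reagent, held 0.136 M of decomposed reagent, more than its 0.0996 M of target. In a flask like north-west with 0.050 M of starting material, the catalyst concentration fell in step, so I scaled the constant to 0.001139 min⁻¹, which put target at 6.64 %; that flask held 8.01 %.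

(The data are simulated with made-up constants, and the scatter is random.)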